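**Plan**

1. Retrosynthesis: the silyl ethers come off last. The C4–O2' bond, which the target lacks, is put back to give a cis-pterocarpan. That is cut at O1–C2 (Mitsunobu), at C3–C4 (carbene C–H insertion) and at O2'–C4 (ether union of the two aryl units). The 1,1-dimethylallyl group goes back to an O4' prenyl ether.
2. Enabling feature: the C2' hydroxyl of ring B can carry C4 as a benzylic ether. O2', C2', C1', C3 and C4 then make a five-membered ring in which C3–C4 is formed. The C4–O2' bond is benzylic and para to O7 of ring A, so it can be cut reductively afterwards.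
3. Forward: ring A benzyl alcohol 9 (six steps) and ring B phenol 13 (two steps) are joined at O2'. Claisen shift, silylation and diazo transfer give 18. Insertion closes the dihydrofuran, reduction and Mitsunobu closure add the pyran, Li/NH3 opens the furan ring, and fluoride frees the hydroxyls.
4. Stereochemistry: C3 is set by the chiral dirhodium carboxylate in the insertion and is not touched again. The cis C4 centre only serves the pyran closure and disappears when C4 becomes CH2.

Key step: step 13

Remark: isoflavan numbering (O1, C2, C3, C4, C4a to C8a, primed atoms for ring B) is used throughout; Rh2(S-PTTL)4 is assumed, by analogy with simpler 2-benzyloxyphenyl diazoacetates, to give the (2R,3S) cis ester, and Rh2(R-PTTL)4 would be used if the sense proved opposite.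

**Route**

Step 1
Reactants: 1 2-iodoresorcinol
Product: 3 2,4-dihydroxy-3-iodobenzaldehyde, via aryliminium chloride 2 (not isolated)
Conditions: POCl3, DMF, MeCN, −15 °C to rt; then H2O, 50 °C
Reagents that add atoms: N,N-dimethylformamide, CN(C)C=O; water, O
Why: Vilsmeier–Haack formylation, in which the chloroiminium ion attacks the only activated free position (C4 and C6 are equivalent, para to one hydroxyl and ortho to the other), the iminium salt blocks a second attack, and hydrolysis gives the aldehyde as with other 2-substituted resorcinols.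

Step 2
Reactants: 3 2,4-dihydroxy-3-iodobenzaldehyde; 4 2-methylbut-3-en-2-ol
Product: 5 2,4-dihydroxy-3-[(1E)-3-hydroxy-3-methylbut-1-en-1-yl]benzaldehyde
Conditions: Pd(OAc)2 (5 mol %), Bu4NCl, NaHCO3, DMF, 70 °C
Reagents that add atoms: none
Why: Heck reaction under phase-transfer conditions, in which the aryl group from oxidative addition to zerovalent palladium adds to the terminal alkene carbon and β-hydride elimination can only run toward the ring because the carbinol carbon is quaternary, so the E alkene should result.

Step 3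
Reactants: 5 2,4-dihydroxy-3-[(1E)-3-hydroxy-3-methylbut-1-en-1-yl]benzaldehyde
Product: 6 2,4-dihydroxy-3-(3-hydroxy-3-methylbutyl)benzaldehyde
Conditions: H2 (1 atm), 10% Pd/C, Ph2S (cat.), EtOAc, rt
Reagents that add atoms: none
Why: Catalytic hydrogenation over sulfide-moderated palladium should saturate the disubstituted alkene while the chelated, electron-rich aryl aldehyde and the tertiary allylic C–O bond are left alone.

Step 4
Reactants: 6 2,4-dihydroxy-3-(3-hydroxy-3-methylbutyl)benzaldehyde
Product: 7 2-hydroxy-3-(3-hydroxy-3-methylbutyl)-4-[(triisopropylsilyl)oxy]benzaldehyde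
Conditions: TIPSCl, imidazole, DMF, 0 °C to rt
Reagents that add atoms: triisopropylsilyl chloride, CC(C)[Si](Cl)(C(C)C)C(C)C
Why: Silylation of the free 4-hydroxyl, since the 2-hydroxyl is held in a hydrogen bond to the aldehyde and the tertiary alcohol does not react with a hindered silyl chloride; the triisopropylsilyl ether is chosen because it withstands the later base and hydride steps.

Step 5
Reactants: 7 2-hydroxy-3-(3-hydroxy-3-methylbutyl)-4-[(triisopropylsilyl)oxy]benzaldehyde
Product: 8 6-formyl-2-(3-hydroxy-3-methylbutyl)-3-[(triisopropylsilyl)oxy]phenyl pivalate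
Conditions: PivCl, Et3N, DMAP (cat.), CH2Cl2, 0 °C to rt
Reagents that add atoms: pivaloyl chloride, CC(C)(C)C(Cl)=O
Why: DMAP-catalysed acylation of the remaining phenol, to which the tertiary alcohol is inert; the pivalate resists phenoxide and DBU later and is removed by LiAlH4 together with the ester.

Step 6
Reactants: 8 6-formyl-2-(3-hydroxy-3-methylbutyl)-3-[(triisopropylsilyl)oxy]phenyl pivalate
Product: 9 6-(hydroxymethyl)-2-(3-hydroxy-3-methylbutyl)-3-[(triisopropylsilyl)oxy]phenyl pivalate
Conditions: BH3·THF, THF, 0 °C; then MeOH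
Reagents that add atoms: none
Why: Borane reduces the aldehyde through a neutral alkoxyborane, so no free benzylic alkoxide arises that could take the neighbouring pivaloyl group by a 1,5-acyl shift (the risk with borohydride), and the aryl ester and silyl ether are not attacked at this temperature.

Step 7
Reactants: 10 2,4-dihydroxyphenylacetic acid
Product: 11 methyl 2-(2,4-dihydroxyphenyl)acetate
Conditions: MeOH, H2SO4 (cat.), reflux
Reagents that add atoms: methanol, CO
Why: Fischer esterification in excess methanol, which also keeps the ortho-hydroxy acid from staying as its lactone.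

Step 8
Reactants: 11 methyl 2-(2,4-dihydroxyphenyl)acetate; 12 prenyl bromide (one equivalent)
Product: 13 methyl 2-{2-hydroxy-4-[(3-methylbut-2-en-1-yl)oxy]phenyl}acetate
Conditions: K2CO3, acetone, rt
Reagents that add atoms: none
Why: Williamson etherification should favour the para hydroxyl, the less hindered of the two (the ortho hydroxyl is flanked by the side chain and hydrogen-bonded to its ester), and the isomeric and doubly alkylated ethers are removed by chromatography.

Step 9
Reactants: 9 ring A benzyl alcohol; 13 methyl 2-{2-hydroxy-4-[(3-methylbut-2-en-1-yl)oxy]phenyl}acetate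
Product: 14 ring B arylacetate carrying the ring A benzyl group on O2' and the prenyl group on O4'
Conditions: PPh3, DIAD, THF, 0 °C to rt
Reagents that add atoms: none
Why: Mitsunobu etherification joins the two units at O2' under neutral conditions, so no electron-rich benzylic halide has to be made and the pivalate and aryl silyl ether never meet carbonate; the tertiary alcohol is not activated and the O4' prenyl ether serves as the protecting group of the second phenol.

Step 10
Reactants: 14 O2'-benzylated O4'-prenyl arylacetate
Product: 16 methyl 2-{4-hydroxy-5-(2-methylbut-3-en-2-yl)-2-[(ring A aryl)methoxy]phenyl}acetate, via cyclohexadienone 15 (not isolated)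
Conditions: PhNEt2, 185 °C, sealed tube, argon
Reagents that add atoms: none
Why: Aromatic Claisen rearrangement, a [3,3] shift of the prenyl ether to C5' followed by enolisation, is directed away from C3', where a quaternary carbon would sit between two ether oxygens; this regiochemistry is known for 2-alkoxy-4-prenyloxyphenyl compounds, and the benzyl ether, pivalate and silyl ether are thermally stable in the basic amine.

Step 11
Reactants: 16 C5' reverse-prenylated phenol with free tertiary alcohol
Product: 17 bis(tert-butyldimethylsilyl) ether (O4' and tertiary oxygen)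
Conditions: TBSOTf, 2,6-lutidine, CH2Cl2, −78 to 0 °C
Reagents that add atoms: tert-butyldimethylsilyl trifluoromethanesulfonate, CC(C)(C)[Si](C)(C)OS(=O)(=O)C(F)(F)F
Why: A silyl triflate with a hindered pyridine base caps both the phenol next to the quaternary carbon and the tertiary alcohol in one operation, removing every O–H bond before the carbene is generated, while the base is too weak to enolise the arylacetate.

Step 12
Reactants: 17 fully protected methyl arylacetate
Product: 18 methyl 2-diazo-2-arylacetate with O2' benzylated by ring A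
Conditions: p-ABSA, DBU, MeCN, 0 °C to rt
Reagents that add atoms: 4-acetamidobenzenesulfonyl azide, CC(=O)Nc1ccc(cc1)S(=O)(=O)N=[N+]=[N-]
Why: Regitz diazo transfer to the amidine-generated arylacetate enolate is the standard entry to aryldiazoacetates, and the hindered aryl silyl ethers and the pivalate tolerate DBU in dry acetonitrile.

Step 13
Reactants: 18 methyl 2-diazo-2-arylacetate with O2' benzylated by ring A
Product: 19 methyl (2R,3S)-cis-2-(ring A aryl)-2,3-dihydrobenzofuran-3-carboxylate
Conditions: Rh2(S-PTTL)4 (dirhodium tetrakis[N-phthaloyl-(S)-tert-leucinate], 2 mol %), toluene, −60 °C, slow addition of 18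
Reagents that add atoms: none
Why: Rh2(S-PTTL)4, a divalent rhodium carboxylate dimer, expels N2 from 18 to give a donor–acceptor rhodium carbene at C3, which takes a hydride-like hydrogen from the O2'–CH2 group (activated by the ether oxygen and by the para-silyloxy ring A) and collapses to the C3–C4 bond in one asynchronous three-centre event. The closest known reaction is the enantioselective intramolecular 1,5-C–H insertion of methyl 2-(2-benzyloxyphenyl)-2-diazoacetates with this catalyst class, which gives cis-2-aryl-2,3-dihydrobenzofuran-3-carboxylates. The one ring formed, the dihydrofuran O2'–C2'–C1'–C3–C4, closes by 1,5-insertion. C3 is set by the N-phthaloyl-tert-leucinate ligands, which leave one face of the carbene open, and C4 follows under the same catalyst control because the ring A aryl group and the ester take the cis arrangement in the insertion transition state (a kinetic product, kept at −60 °C without base). The step needs insertion to outrun cyclopropanation of the vinyl group, cycloaddition to ring A and O–H insertion: the vinyl group is meta to the carbene-bearing carbon and cannot reach it, intermolecular paths are suppressed by slow addition at high dilution, and every hydroxyl is capped.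

Step 14
Reactants: 19 methyl (2R,3S)-cis-dihydrobenzofuran-3-carboxylate
Product: 20 (2R,3R)-cis diol (C2 hydroxymethyl group and free C8a phenol)
Conditions: LiAlH4, THF, −20 to 0 °C; then H2O, aq. NaOH
Reagents that add atoms: none
Why: Hydride reduction turns the ester into the C2 alcohol and cleaves the aryl pivalate in the same operation, and it is faster than deprotonation at C3, so the cis arrangement should be kept (the descriptor at C3 changes only because the priorities change).

Step 15
Reactants: 20 (2R,3R)-cis diol
Product: 21 (6aR,11aR)-cis-pterocarpan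
Conditions: PPh3, DIAD, THF (0.01 M), 0 °C to rt
Reagents that add atoms: none
Why: Intramolecular Mitsunobu etherification (6-exo-tet attack of the C8a phenoxide on the activated primary carbon C2) closes the pyran ring, which is possible only because the hydroxymethyl group and ring A are cis; no stereocentre takes part in the substitution.

Step 16
Reactants: 21 (6aR,11aR)-cis-pterocarpan
Product: 22 (3R)-2'-hydroxyisoflavan with three silyl ethers
Conditions: Li, NH3(l)/THF, −78 °C; then solid NH4Cl
Reagents that add atoms: none
Why: Dissolving-metal cleavage of a benzyl aryl ether: electron transfer breaks the C4–O2' bond, the only benzylic C–O bond in the molecule, to a phenoxide and a benzylic anion that ammonia protonates, while without an added alcohol the arenes, the isolated vinyl group and the silyl ethers should not be reduced in a short contact time; C3 is not involved.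

Step 17
Reactants: 22 (3R)-2'-hydroxyisoflavan with three silyl ethers
Product: 23 target, (3R)-3-[2,4-dihydroxy-5-(2-methylbut-3-en-2-yl)phenyl]-8-(3-hydroxy-3-methylbutyl)chroman-7-ol
Conditions: Bu4NF, THF, 0 to 50 °C; then pH 7 buffer
Reagents that add atoms: none
Why: Fluoride cleaves the two aryl silyl ethers readily and the tertiary silyl ether on warming, and the non-acidic conditions and neutral work-up avoid cyclisation of the phenols onto the 1,1-dimethylallyl group or the tertiary alcohol.

**Compound list**

1 | 2-iodoresorcinol (2-iodobenzene-1,3-diol) | Oc1cccc(O)c1I | starting material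
2 | N-[(2,4-dihydroxy-3-iodophenyl)methylidene]-N-methylmethanaminium chloride | C[N+](C)=Cc1ccc(O)c(I)c1O.[Cl-] | intermediate
3 | 2,4-dihydroxy-3-iodobenzaldehyde | O=Cc1ccc(O)c(I)c1O | intermediate
4 | 2-methylbut-3-en-2-ol | C=CC(C)(C)O | starting material
5 | 2,4-dihydroxy-3-[(1E)-3-hydroxy-3-methylbut-1-en-1-yl]benzaldehyde | O=Cc1ccc(O)c(/C=C/C(C)(C)O)c1O | intermediate
6 | 2,4-dihydroxy-3-(3-hydroxy-3-methylbutyl)benzaldehyde | O=Cc1ccc(O)c(CCC(C)(C)O)c1O | intermediate
7 | 2-hydroxy-3-(3-hydroxy-3-methylbutyl)-4-[(triisopropylsilyl)oxy]benzaldehyde | O=Cc1ccc(O[Si](C(C)C)(C(C)C)C(C)C)c(CCC(C)(C)O)c1O | intermediate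
8 | 6-formyl-2-(3-hydroxy-3-methylbutyl)-3-[(triisopropylsilyl)oxy]phenyl 2,2-dimethylpropanoate | O=Cc1ccc(O[Si](C(C)C)(C(C)C)C(C)C)c(CCC(C)(C)O)c1OC(=O)C(C)(C)C | intermediate
9 | 6-(hydroxymethyl)-2-(3-hydroxy-3-methylbutyl)-3-[(triisopropylsilyl)oxy]phenyl 2,2-dimethylpropanoate | OCc1ccc(O[Si](C(C)C)(C(C)C)C(C)C)c(CCC(C)(C)O)c1OC(=O)C(C)(C)C | intermediate
10 | 2,4-dihydroxyphenylacetic acid | OC(=O)Cc1ccc(O)cc1O | starting material
11 | methyl 2-(2,4-dihydroxyphenyl)acetate | COC(=O)Cc1ccc(O)cc1O | intermediate
12 | prenyl bromide (1-bromo-3-methylbut-2-ene) | CC(C)=CCBr | starting material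
13 | methyl 2-{2-hydroxy-4-[(3-methylbut-2-en-1-yl)oxy]phenyl}acetate | COC(=O)Cc1ccc(OCC=C(C)C)cc1O | intermediate
14 | methyl 2-{2-({2-[(2,2-dimethylpropanoyl)oxy]-3-(3-hydroxy-3-methylbutyl)-4-[(triisopropylsilyl)oxy]phenyl}methoxy)-4-[(3-methylbut-2-en-1-yl)oxy]phenyl}acetate | COC(=O)Cc1ccc(OCC=C(C)C)cc1OCc1ccc(O[Si](C(C)C)(C(C)C)C(C)C)c(CCC(C)(C)O)c1OC(=O)C(C)(C)C | intermediate
15 | methyl 2-[6-({2-[(2,2-dimethylpropanoyl)oxy]-3-(3-hydroxy-3-methylbutyl)-4-[(triisopropylsilyl)oxy]phenyl}methoxy)-3-(2-methylbut-3-en-2-yl)-4-oxocyclohexa-1,5-dien-1-yl]acetate (dienone tautomer of 16) | COC(=O)CC1=CC(C(C)(C)C=C)C(=O)C=C1OCc1ccc(O[Si](C(C)C)(C(C)C)C(C)C)c(CCC(C)(C)O)c1OC(=O)C(C)(C)C | intermediate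
16 | methyl 2-[2-({2-[(2,2-dimethylpropanoyl)oxy]-3-(3-hydroxy-3-methylbutyl)-4-[(triisopropylsilyl)oxy]phenyl}methoxy)-4-hydroxy-5-(2-methylbut-3-en-2-yl)phenyl]acetate | COC(=O)Cc1cc(C(C)(C)C=C)c(O)cc1OCc1ccc(O[Si](C(C)C)(C(C)C)C(C)C)c(CCC(C)(C)O)c1OC(=O)C(C)(C)C | intermediate
17 | methyl 2-[4-[(tert-butyldimethylsilyl)oxy]-2-({3-{3-[(tert-butyldimethylsilyl)oxy]-3-methylbutyl}-2-[(2,2-dimethylpropanoyl)oxy]-4-[(triisopropylsilyl)oxy]phenyl}methoxy)-5-(2-methylbut-3-en-2-yl)phenyl]acetate | COC(=O)Cc1cc(C(C)(C)C=C)c(O[Si](C)(C)C(C)(C)C)cc1OCc1ccc(O[Si](C(C)C)(C(C)C)C(C)C)c(CCC(C)(C)O[Si](C)(C)C(C)(C)C)c1OC(=O)C(C)(C)C | intermediate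
18 | methyl 2-diazo-2-[4-[(tert-butyldimethylsilyl)oxy]-2-({3-{3-[(tert-butyldimethylsilyl)oxy]-3-methylbutyl}-2-[(2,2-dimethylpropanoyl)oxy]-4-[(triisopropylsilyl)oxy]phenyl}methoxy)-5-(2-methylbut-3-en-2-yl)phenyl]acetate | COC(=O)C(=[N+]=[N-])c1cc(C(C)(C)C=C)c(O[Si](C)(C)C(C)(C)C)cc1OCc1ccc(O[Si](C(C)C)(C(C)C)C(C)C)c(CCC(C)(C)O[Si](C)(C)C(C)(C)C)c1OC(=O)C(C)(C)C | intermediate
19 | methyl (2R,3S)-6-[(tert-butyldimethylsilyl)oxy]-2-{3-{3-[(tert-butyldimethylsilyl)oxy]-3-methylbutyl}-2-[(2,2-dimethylpropanoyl)oxy]-4-[(triisopropylsilyl)oxy]phenyl}-5-(2-methylbut-3-en-2-yl)-2,3-dihydro-1-benzofuran-3-carboxylate (2,3-cis) | COC(=O)[C@@H]1[C@H](c2ccc(O[Si](C(C)C)(C(C)C)C(C)C)c(CCC(C)(C)O[Si](C)(C)C(C)(C)C)c2OC(=O)C(C)(C)C)Oc2cc(O[Si](C)(C)C(C)(C)C)c(C(C)(C)C=C)cc21 | intermediate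
20 | 6-[(2R,3R)-6-[(tert-butyldimethylsilyl)oxy]-3-(hydroxymethyl)-5-(2-methylbut-3-en-2-yl)-2,3-dihydro-1-benzofuran-2-yl]-2-{3-[(tert-butyldimethylsilyl)oxy]-3-methylbutyl}-3-[(triisopropylsilyl)oxy]phenol (2,3-cis) | OC[C@@H]1[C@H](c2ccc(O[Si](C(C)C)(C(C)C)C(C)C)c(CCC(C)(C)O[Si](C)(C)C(C)(C)C)c2O)Oc2cc(O[Si](C)(C)C(C)(C)C)c(C(C)(C)C=C)cc21 | intermediate
21 | (6aR,11aR)-9-[(tert-butyldimethylsilyl)oxy]-4-{3-[(tert-butyldimethylsilyl)oxy]-3-methylbutyl}-8-(2-methylbut-3-en-2-yl)-3-[(triisopropylsilyl)oxy]-6a,11a-dihydro-6H-[1]benzofuro[3,2-c]chromene (cis-pterocarpan) | C3[C@@H]1[C@H](c2ccc(O[Si](C(C)C)(C(C)C)C(C)C)c(CCC(C)(C)O[Si](C)(C)C(C)(C)C)c2O3)Oc2cc(O[Si](C)(C)C(C)(C)C)c(C(C)(C)C=C)cc21 | intermediate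
22 | 5-[(tert-butyldimethylsilyl)oxy]-2-[(3R)-8-{3-[(tert-butyldimethylsilyl)oxy]-3-methylbutyl}-7-[(triisopropylsilyl)oxy]-3,4-dihydro-2H-chromen-3-yl]-4-(2-methylbut-3-en-2-yl)phenol | C=CC(C)(C)c1cc([C@@H]2COc3c(ccc(O[Si](C(C)C)(C(C)C)C(C)C)c3CCC(C)(C)O[Si](C)(C)C(C)(C)C)C2)c(O)cc1O[Si](C)(C)C(C)(C)C | intermediate
23 | 4-[(3R)-7-hydroxy-8-(3-hydroxy-3-methylbutyl)-3,4-dihydro-2H-chromen-3-yl]-6-(2-methylbut-3-en-2-yl)benzene-1,3-diol (CNP0420388.1) | C=CC(C)(C)c1cc([C@@H]2COc3c(ccc(O)c3CCC(C)(C)O)C2)c(O)cc1O | target

**Step count and risks**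

Total step count: 17. Longest linear sequence: 15 steps (steps 1 to 6, then 9 to 17); steps 7 and 8 form the short ring B branch.

Steps most likely to fail:

Step 13. The ortho pivalate on ring A and the large silyl ethers lie close to the catalyst pocket, so discrimination between the two carbene faces may be less complete than with unsubstituted benzyl ethers. The fallback replaces reliance on catalyst control alone by separation of diastereomers. It sets out from diol 20 of insufficient enantiomeric purity, obtained through steps 13 and 14 as described. The primary hydroxyl of 20 is esterified with (S)-naproxen (EDC·HCl, DMAP, CH2Cl2, 0 °C; the doubly ortho-substituted phenol reacts more slowly). This gives [(2R,3R)-2-aryl-2,3-dihydrobenzofuran-3-yl]methyl (2S)-2-(6-methoxynaphthalen-2-yl)propanoate F1, which is freed from its (2S,3S) diastereomer by chromatography or crystallisation. LiAlH4 in THF at 0 °C then returns the route to 20 as a single enantiomer.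

Step 10. On the fully assembled ether, prolonged heating may carry the new ortho-(1,1-dimethylallyl)phenol on to the abnormal Claisen isomer or to cyclised products, and some migration to C3' may occur. The fallback moves the rearrangement to the small ring B unit and relies on steric differentiation of the two phenols in the union. It sets out from 13, which is heated alone (PhNEt2, 185 °C; any benzofuranone formed by loss of methanol is reopened with MeOH and Et3N) to give methyl 2-[2,4-dihydroxy-5-(2-methylbut-3-en-2-yl)phenyl]acetate F2. The O2' hydroxyl of F2, flanked only by the CH2CO2Me group, is then etherified with benzyl alcohol 9 (PPh3, DIAD, THF) in preference to the O4' hydroxyl, which is shielded by the adjacent quaternary carbon. The route is rejoined at 16.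

Step 16. Electron transfer may not stay confined to the benzylic C–O bond, leading to partial reduction of the electron-rich rings or loss of aryl silyl groups, or the cleavage may stall for want of solubility. The fallback breaks the same bond heterolytically instead of by electron transfer. It sets out from 21, which is treated with Et3SiH and BF3·OEt2 in CH2Cl2 at −78 °C: the Lewis acid ionises the C4–O2' bond to a C4 cation stabilised by the para-silyloxy group at C7, and the silane delivers hydride before C3 can lose its proton. The route is rejoined at 22, and this fallback makes no new compound (F0).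

**Further compounds**

F1 | step 13 | [(2R,3R)-6-[(tert-butyldimethylsilyl)oxy]-2-{3-{3-[(tert-butyldimethylsilyl)oxy]-3-methylbutyl}-2-hydroxy-4-[(triisopropylsilyl)oxy]phenyl}-5-(2-methylbut-3-en-2-yl)-2,3-dihydro-1-benzofuran-3-yl]methyl (2S)-2-(6-methoxynaphthalen-2-yl)propanoate | C[C@H](C(=O)OC[C@@H]1[C@H](c2ccc(O[Si](C(C)C)(C(C)C)C(C)C)c(CCC(C)(C)O[Si](C)(C)C(C)(C)C)c2O)Oc2cc(O[Si](C)(C)C(C)(C)C)c(C(C)(C)C=C)cc21)c1ccc2cc(OC)ccc2c1
F2 | step 10 | methyl 2-[2,4-dihydroxy-5-(2-methylbut-3-en-2-yl)phenyl]acetate | COC(=O)Cc1cc(C(C)(C)C=C)c(O)cc1O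
F0 | step 16 | none | none
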